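**Strategy.** Everything rests on cutting the C2–C3 bond of the chroman (dihydropyran ring, chroman numbering) and the aryl–C2 bond of the flavanone. The chroman is closed by an internal-redox 1,5-hydride shift/cyclization of a salicylaldehyde-derived arylidene malonate carrying a Mitsunobu-installed (R)-propargylic ether: the aldehyde carbon (future C4) takes the O1-bound C2–H as hydride and the malonate carbon (C3) bonds to the oxocarbenium C2. One operation should make C2–C3, reduce C4 to CH2 and convert the secondary ether centre into quaternary C2 with chirality transfer. It exploits the 1,5-relationship of C2–H and C4 across O1–C8a–C4a and the C8 oxygen ortho to O1. A rhodium-catalysed asymmetric arylation of a chromone then sets the flavanone centre.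

Key step: step 4

Assumption (chemistry): in step 4 the new C2–C3 bond is taken to form on the face of C2 that the hydride vacates (net retention); if the opposite sense were found, the (R)-enantiomer of alkynol 3 would be used, all else unchanged.

**Step 1**
Reactants: 1 5-bromo-2,3-dihydroxybenzaldehyde
Product: 2 5-bromo-2-hydroxy-3-[(triisopropylsilyl)oxy]benzaldehyde
Conditions: TIPSCl (1.05 equiv), imidazole, DMF, 0 °C
Reagents that add atoms: chlorotriisopropylsilane (TIPSCl), CC(C)[Si](Cl)(C(C)C)C(C)C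
Why: Selective phenol silylation should take the C3 hydroxyl, the more accessible and nucleophilic one, because the C2 hydroxyl is tied up in the hydrogen bond to the aldehyde.

**Step 2**
Reactants: 2 5-bromo-2-hydroxy-3-[(triisopropylsilyl)oxy]benzaldehyde; 3 (S)-4-(trimethylsilyl)but-3-yn-2-ol
Product: 4 5-bromo-3-[(triisopropylsilyl)oxy]-2-{[(2R)-4-(trimethylsilyl)but-3-yn-2-yl]oxy}benzaldehyde
Conditions: PPh3, DIAD, THF, 0 °C to rt
Reagents that add atoms: none
Why: Mitsunobu etherification of the acidic salicylaldehyde phenol with the secondary propargylic alcohol proceeds by SN2 inversion, so the (S)-carbinol becomes the (R)-aryl ether centre that will be chroman C2.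

**Step 3**
Reactants: 4 5-bromo-3-[(triisopropylsilyl)oxy]-2-{[(2R)-4-(trimethylsilyl)but-3-yn-2-yl]oxy}benzaldehyde; 5 diallyl malonate
Product: 6 diallyl 2-[(5-bromo-3-[(triisopropylsilyl)oxy]-2-{[(2R)-4-(trimethylsilyl)but-3-yn-2-yl]oxy}phenyl)methylidene]propanedioate
Conditions: piperidine (cat.), AcOH (cat.), toluene, reflux, Dean–Stark
Reagents that add atoms: none
Why: Knoevenagel condensation with azeotropic removal of water should give the arylidene malonate that serves as the hydride acceptor.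

**Step 4**
Reactants: 6 diallyl 2-[(5-bromo-3-[(triisopropylsilyl)oxy]-2-{[(2R)-4-(trimethylsilyl)but-3-yn-2-yl]oxy}phenyl)methylidene]propanedioate
Product: 8 diallyl (2S)-6-bromo-2-methyl-8-[(triisopropylsilyl)oxy]-2-[(trimethylsilyl)ethynyl]chromane-3,3-dicarboxylate, via oxocarbenium malonate zwitterion 7 (not isolated)
Conditions: Sc(OTf)3 (10 mol %), ClCH2CH2Cl, 80 °C
Reagents that add atoms: none
Why: Internal-redox 1,5-hydride shift/cyclization: Sc(OTf)3 chelates the malonate, the benzylic carbon (future C4) takes the O1-bound C2–H through space as hydride, and the scandium-bound malonate carbon (C3) of zwitterion 7 collapses onto the oxocarbenium carbon C2. The closest known reaction type is the Lewis acid-catalysed hydride shift/cyclization of ortho-alkoxy arylidene malonates to 3,3-disubstituted chromans, including chirality-transferring cases with tertiary C–H donors (self-reproduction of chirality). The dihydropyran ring closes in a 6-endo-trig mode, C3 adding to the endocyclic O1=C2 bond. The one new stereocentre, C2, is controlled by the (R)-ether centre itself: hydride leaves and C3 enters on the same face while rotation about C8a–O1 in the short-lived helical zwitterion is blocked by the C8 silyloxy group and the C4a side arm, so C3 should take the place of H (2S). The step needs hydride donation from the single C–H held 1,5 to C4, which the C8–OTIPS buttress ortho to O1 presses toward the acceptor, and attack at C2 instead of the alkyne terminus, secured by six- against eight-membered ring closure.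

**Step 5**
Reactants: 8 diallyl (2S)-6-bromo-2-methyl-8-[(triisopropylsilyl)oxy]-2-[(trimethylsilyl)ethynyl]chromane-3,3-dicarboxylate
Product: 9 (2S)-6-bromo-2-methyl-8-[(triisopropylsilyl)oxy]-2-[(trimethylsilyl)ethynyl]chromane-3,3-dicarboxylic acid
Conditions: Pd(PPh3)4 (5 mol %), morpholine, THF, rt; mildly acidic work-up
Reagents that add atoms: none
Why: Tsuji–Trost deallylation (allyl transfer to morpholine) should unmask both acids under neutral conditions that spare the aryl silyl ether and the silylalkyne, and oxidative addition to the electron-rich aryl bromide is slow at rt.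

**Step 6**
Reactants: 9 (2S)-6-bromo-2-methyl-8-[(triisopropylsilyl)oxy]-2-[(trimethylsilyl)ethynyl]chromane-3,3-dicarboxylic acid
Product: 11 (2S)-6-bromo-2-methyl-8-[(triisopropylsilyl)oxy]-2-[(trimethylsilyl)ethynyl]chromane, via monoacid 10 (not isolated)
Conditions: 9-mesityl-10-phenylacridinium tetrafluoroborate (5 mol %), PhSSPh (10 mol %), i-Pr2NEt, CF3CH2OH, blue LEDs, rt
Reagents that add atoms: none
Why: Acridinium photoredox hydrodecarboxylation, known as a one-pot two-fold process for malonic acids: each carboxylate is oxidised, loses CO2, and the C3 radical is quenched by thiol hydrogen-atom transfer, so no C3 carbanion arises that could expel the O1 aryloxide and scramble C2.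

**Step 7**
Reactants: 11 (2S)-6-bromo-2-methyl-8-[(triisopropylsilyl)oxy]-2-[(trimethylsilyl)ethynyl]chromane
Product: 12 (2S)-6-bromo-2-ethynyl-2-methyl-8-[(triisopropylsilyl)oxy]chromane
Conditions: K2CO3 (0.2 equiv), MeOH/THF, 0 °C
Reagents that add atoms: none
Why: Carbonate-catalysed methanolysis of the C(sp)–Si bond (protodesilylation) should free the terminal alkyne while the bulkier aryl triisopropylsilyl ether persists at 0 °C.

**Step 8**
Reactants: 12 (2S)-6-bromo-2-ethynyl-2-methyl-8-[(triisopropylsilyl)oxy]chromane; 13 1-bromo-2-methylprop-1-ene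
Product: 16 (2S)-6-bromo-2-methyl-2-[(1E)-4-methylpenta-1,3-dien-1-yl]-8-[(triisopropylsilyl)oxy]chromane, via alkenylzirconocene chloride 14 (not isolated), via alkenylzinc chloride 15 (not isolated)
Conditions: Cp2Zr(H)Cl, THF, rt; then ZnCl2, Pd(PPh3)4 (5 mol %), 13 (3 equiv), rt
Reagents that add atoms: none
Why: Syn hydrozirconation places the metal on the terminal carbon to give the (E)-alkenyl species, and zinc-assisted Negishi coupling proceeds with retention to set the (1E)-diene; the vinyl bromide in excess should outcompete the electron-rich aryl bromide in oxidative addition at rt.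

**Step 9**
Reactants: 16 (2S)-6-bromo-2-methyl-2-[(1E)-4-methylpenta-1,3-dien-1-yl]-8-[(triisopropylsilyl)oxy]chromane
Product: 19 {(2S)-2-methyl-2-[(1E)-4-methylpenta-1,3-dien-1-yl]-8-[(triisopropylsilyl)oxy]chroman-6-yl}boronic acid, via aryllithium 17 (not isolated), via lithium triisopropoxyborate 18 (not isolated)
Conditions: t-BuLi (2.1 equiv), Et2O, −78 °C; B(OiPr)3; aq. NH4Cl
Reagents that add atoms: triisopropyl borate, CC(C)OB(OC(C)C)OC(C)C; water, O
Why: Lithiation–borylation: bromine–lithium exchange at −78 °C is far faster than any addition to the diene, and mild hydrolysis of the borate gives the arylboronic acid without acid that would ionise the tertiary dienyl ether.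

**Step 10**
Reactants: 20 2',4',6'-trihydroxyacetophenone
Product: 21 1-{2,4-bis[(tert-butyldimethylsilyl)oxy]-6-hydroxyphenyl}ethanone
Conditions: TBSCl (2.2 equiv), imidazole, DMF, 0 °C to rt
Reagents that add atoms: tert-butylchlorodimethylsilane (TBSCl), CC(C)(C)[Si](C)(C)Cl
Why: Selective phenol silylation should take the para hydroxyl and one ortho hydroxyl, the remaining ortho hydroxyl staying free because it is hydrogen-bonded to the ketone.

**Step 11**
Reactants: 21 1-{2,4-bis[(tert-butyldimethylsilyl)oxy]-6-hydroxyphenyl}ethanone; 22 3-methylbut-2-en-1-ol (prenol)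
Product: 23 1-{2,4-bis[(tert-butyldimethylsilyl)oxy]-6-[(3-methylbut-2-en-1-yl)oxy]phenyl}ethanone
Conditions: PPh3, DIAD, THF, 0 °C to rt
Reagents that add atoms: none
Why: Mitsunobu O-alkylation of the hydrogen-bonded phenol under neutral conditions should give the aryl prenyl ether without disturbing the silyl ethers.

**Step 12**
Reactants: 23 1-{2,4-bis[(tert-butyldimethylsilyl)oxy]-6-[(3-methylbut-2-en-1-yl)oxy]phenyl}ethanone
Product: 26 1-{2,4-bis[(tert-butyldimethylsilyl)oxy]-6-hydroxy-3-(3-methylbut-2-en-1-yl)phenyl}ethanone, via ortho-dienone 24 (not isolated), via para-dienone 25 (not isolated)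
Conditions: Eu(fod)3 (10 mol %), CHCl3, 80 °C (sealed)
Reagents that add atoms: none
Why: Europium-catalysed tandem Claisen–Cope rearrangement: chelation of the ketone and ether oxygens triggers the ortho [3,3] shift to 24, whose Cope [3,3] shift to 25 should outrun enolisation and deliver the normal prenyl group para to the oxygen, between the two silyloxy groups, before tautomerisation.

**Step 13**
Reactants: 26 1-{2,4-bis[(tert-butyldimethylsilyl)oxy]-6-hydroxy-3-(3-methylbut-2-en-1-yl)phenyl}ethanone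
Product: 28 5,7-bis[(tert-butyldimethylsilyl)oxy]-6-(3-methylbut-2-en-1-yl)-4H-chromen-4-one, via enaminone 27 (not isolated)
Conditions: DMF-DMA, toluene, 90 °C; then AcOH, 60 °C
Reagents that add atoms: N,N-dimethylformamide dimethyl acetal (DMF-DMA), COC(OC)N(C)C
Why: Enaminone route to chromones: condensation at the methyl ketone gives 27, and acid-promoted addition of the only free phenol with loss of dimethylamine closes the pyranone, so the prenyl group ends at C6.

**Step 14**
Reactants: 19 {(2S)-2-methyl-2-[(1E)-4-methylpenta-1,3-dien-1-yl]-8-[(triisopropylsilyl)oxy]chroman-6-yl}boronic acid; 28 5,7-bis[(tert-butyldimethylsilyl)oxy]-6-(3-methylbut-2-en-1-yl)-4H-chromen-4-one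
Product: 29 (2S)-5,7-bis[(tert-butyldimethylsilyl)oxy]-2-{(2S)-2-methyl-2-[(1E)-4-methylpenta-1,3-dien-1-yl]-8-[(triisopropylsilyl)oxy]chroman-6-yl}-6-(3-methylbut-2-en-1-yl)chroman-4-one
Conditions: [Rh(OH)(cod)]2 (2.5 mol %), (S)-MeO-F12-BIPHEP [(S)-6,6'-dimethoxy-2,2'-bis{bis(3,4,5-trifluorophenyl)phosphino}biphenyl] (5.5 mol %), 28 (1.5 equiv), toluene/H2O (10:1), 40 °C
Reagents that add atoms: none
Why: Rhodium-catalysed asymmetric 1,4-addition of an arylboronic acid to a chromone: the aryl–rhodium species bearing the electron-poor bisphosphine inserts the C2=C3 bond on one face and water protonates the rhodium enolate, setting flavanone C2 as S by catalyst control (sense predicted from the quadrant model for cyclic enones, to be confirmed with phenylboronic acid before the fragments are committed), while base-free conditions avoid retro-oxa-Michael racemisation and silyl loss.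

**Step 15**
Reactants: 29 (2S)-5,7-bis[(tert-butyldimethylsilyl)oxy]-2-{(2S)-2-methyl-2-[(1E)-4-methylpenta-1,3-dien-1-yl]-8-[(triisopropylsilyl)oxy]chroman-6-yl}-6-(3-methylbut-2-en-1-yl)chroman-4-one
Product: 30 (2S)-5,7-dihydroxy-2-{(2S)-8-hydroxy-2-methyl-2-[(1E)-4-methylpenta-1,3-dien-1-yl]chroman-6-yl}-6-(3-methylbut-2-en-1-yl)chroman-4-one
Conditions: TBAF (3.3 equiv), AcOH (3.3 equiv), THF, 0 °C
Reagents that add atoms: none
Why: Buffered fluoride desilylation should cleave the three aryl silyl ethers without acid that would ionise the tertiary dienyl ether at chroman C2 and without free base that would open and racemise the flavanone.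

**Compound list**

1 | 5-bromo-2,3-dihydroxybenzaldehyde | O=Cc1cc(Br)cc(O)c1O | starting material
2 | 5-bromo-2-hydroxy-3-[(triisopropylsilyl)oxy]benzaldehyde | O=Cc1cc(Br)cc(O[Si](C(C)C)(C(C)C)C(C)C)c1O | intermediate
3 | (S)-4-(trimethylsilyl)but-3-yn-2-ol | C[C@H](O)C#C[Si](C)(C)C | starting material
4 | 5-bromo-3-[(triisopropylsilyl)oxy]-2-{[(2R)-4-(trimethylsilyl)but-3-yn-2-yl]oxy}benzaldehyde | C[C@@H](Oc1c(C=O)cc(Br)cc1O[Si](C(C)C)(C(C)C)C(C)C)C#C[Si](C)(C)C | intermediate
5 | diallyl malonate | C=CCOC(=O)CC(=O)OCC=C | starting material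
6 | diallyl 2-[(5-bromo-3-[(triisopropylsilyl)oxy]-2-{[(2R)-4-(trimethylsilyl)but-3-yn-2-yl]oxy}phenyl)methylidene]propanedioate | C[C@@H](Oc1c(C=C(C(=O)OCC=C)C(=O)OCC=C)cc(Br)cc1O[Si](C(C)C)(C(C)C)C(C)C)C#C[Si](C)(C)C | intermediate
7 | zwitterion after hydride shift: aryl oxocarbenium (O1=C2) with benzylmalonate carbanion | CC(=[O+]c1c(C[C-](C(=O)OCC=C)C(=O)OCC=C)cc(Br)cc1O[Si](C(C)C)(C(C)C)C(C)C)C#C[Si](C)(C)C | intermediate
8 | diallyl (2S)-6-bromo-2-methyl-8-[(triisopropylsilyl)oxy]-2-[(trimethylsilyl)ethynyl]chromane-3,3-dicarboxylate | C[Si](C)(C)C#C[C@]1(C)C(C(=O)OCC=C)(C(=O)OCC=C)Cc2cc(Br)cc(O[Si](C(C)C)(C(C)C)C(C)C)c2O1 | intermediate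
9 | (2S)-6-bromo-2-methyl-8-[(triisopropylsilyl)oxy]-2-[(trimethylsilyl)ethynyl]chromane-3,3-dicarboxylic acid | C[Si](C)(C)C#C[C@]1(C)C(C(=O)O)(C(=O)O)Cc2cc(Br)cc(O[Si](C(C)C)(C(C)C)C(C)C)c2O1 | intermediate
10 | (2S)-6-bromo-2-methyl-8-[(triisopropylsilyl)oxy]-2-[(trimethylsilyl)ethynyl]chromane-3-carboxylic acid (C3 epimers) | C[Si](C)(C)C#C[C@]1(C)C(C(=O)O)Cc2cc(Br)cc(O[Si](C(C)C)(C(C)C)C(C)C)c2O1 | intermediate
11 | (2S)-6-bromo-2-methyl-8-[(triisopropylsilyl)oxy]-2-[(trimethylsilyl)ethynyl]chromane | C[Si](C)(C)C#C[C@]1(C)CCc2cc(Br)cc(O[Si](C(C)C)(C(C)C)C(C)C)c2O1 | intermediate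
12 | (2S)-6-bromo-2-ethynyl-2-methyl-8-[(triisopropylsilyl)oxy]chromane | C#C[C@]1(C)CCc2cc(Br)cc(O[Si](C(C)C)(C(C)C)C(C)C)c2O1 | intermediate
13 | 1-bromo-2-methylprop-1-ene | CC(C)=CBr | starting material
14 | (E)-alkenylzirconocene chloride from 12 | Cl[Zr](/C=C/[C@]1(C)CCc2cc(Br)cc(O[Si](C(C)C)(C(C)C)C(C)C)c2O1)(C1C=CC=C1)C1C=CC=C1 | intermediate
15 | (E)-alkenylzinc chloride from 14 | Cl[Zn]/C=C/[C@]1(C)CCc2cc(Br)cc(O[Si](C(C)C)(C(C)C)C(C)C)c2O1 | intermediate
16 | (2S)-6-bromo-2-methyl-2-[(1E)-4-methylpenta-1,3-dien-1-yl]-8-[(triisopropylsilyl)oxy]chromane | CC(C)=C/C=C/[C@]1(C)CCc2cc(Br)cc(O[Si](C(C)C)(C(C)C)C(C)C)c2O1 | intermediate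
17 | chroman-6-yllithium from 16 | CC(C)=C/C=C/[C@]1(C)CCc2cc([Li])cc(O[Si](C(C)C)(C(C)C)C(C)C)c2O1 | intermediate
18 | lithium (chroman-6-yl)triisopropoxyborate | CC(C)=C/C=C/[C@]1(C)CCc2cc([B-](OC(C)C)(OC(C)C)OC(C)C)cc(O[Si](C(C)C)(C(C)C)C(C)C)c2O1.[Li+] | intermediate
19 | {(2S)-2-methyl-2-[(1E)-4-methylpenta-1,3-dien-1-yl]-8-[(triisopropylsilyl)oxy]chroman-6-yl}boronic acid | CC(C)=C/C=C/[C@]1(C)CCc2cc(B(O)O)cc(O[Si](C(C)C)(C(C)C)C(C)C)c2O1 | intermediate
20 | 2',4',6'-trihydroxyacetophenone | CC(=O)c1c(O)cc(O)cc1O | starting material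
21 | 1-{2,4-bis[(tert-butyldimethylsilyl)oxy]-6-hydroxyphenyl}ethanone | CC(=O)c1c(O)cc(O[Si](C)(C)C(C)(C)C)cc1O[Si](C)(C)C(C)(C)C | intermediate
22 | 3-methylbut-2-en-1-ol (prenol) | CC(C)=CCO | starting material
23 | 1-{2,4-bis[(tert-butyldimethylsilyl)oxy]-6-[(3-methylbut-2-en-1-yl)oxy]phenyl}ethanone | CC(=O)c1c(OCC=C(C)C)cc(O[Si](C)(C)C(C)(C)C)cc1O[Si](C)(C)C(C)(C)C | intermediate
24 | ortho-dienone: 2-acetyl-3,5-bis(silyloxy)-6-(2-methylbut-3-en-2-yl)cyclohexa-2,4-dien-1-one | CC(=O)C1=C(O[Si](C)(C)C(C)(C)C)C=C(O[Si](C)(C)C(C)(C)C)C(C(C)(C)C=C)C1=O | intermediate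
25 | para-dienone: 2-acetyl-3,5-bis(silyloxy)-4-(3-methylbut-2-en-1-yl)cyclohexa-2,5-dien-1-one | CC(=O)C1=C(O[Si](C)(C)C(C)(C)C)C(CC=C(C)C)C(O[Si](C)(C)C(C)(C)C)=CC1=O | intermediate
26 | 1-{2,4-bis[(tert-butyldimethylsilyl)oxy]-6-hydroxy-3-(3-methylbut-2-en-1-yl)phenyl}ethanone | CC(=O)c1c(O)cc(O[Si](C)(C)C(C)(C)C)c(CC=C(C)C)c1O[Si](C)(C)C(C)(C)C | intermediate
27 | (E)-3-(dimethylamino)-1-aryl-prop-2-en-1-one (enaminone of 26) | CN(C)/C=C/C(=O)c1c(O)cc(O[Si](C)(C)C(C)(C)C)c(CC=C(C)C)c1O[Si](C)(C)C(C)(C)C | intermediate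
28 | 5,7-bis[(tert-butyldimethylsilyl)oxy]-6-(3-methylbut-2-en-1-yl)-4H-chromen-4-one | O=c1ccoc2cc(O[Si](C)(C)C(C)(C)C)c(CC=C(C)C)c(O[Si](C)(C)C(C)(C)C)c12 | intermediate
29 | (2S)-5,7-bis[(tert-butyldimethylsilyl)oxy]-2-{(2S)-2-methyl-2-[(1E)-4-methylpenta-1,3-dien-1-yl]-8-[(triisopropylsilyl)oxy]chroman-6-yl}-6-(3-methylbut-2-en-1-yl)chroman-4-one | CC(C)=C/C=C/[C@]1(C)CCc2cc([C@@H]3CC(=O)c4c(cc(O[Si](C)(C)C(C)(C)C)c(CC=C(C)C)c4O[Si](C)(C)C(C)(C)C)O3)cc(O[Si](C(C)C)(C(C)C)C(C)C)c2O1 | intermediate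
30 | (2S)-5,7-dihydroxy-2-{(2S)-8-hydroxy-2-methyl-2-[(1E)-4-methylpenta-1,3-dien-1-yl]chroman-6-yl}-6-(3-methylbut-2-en-1-yl)chroman-4-one | CC(C)=C/C=C/[C@]1(C)CCc2cc([C@@H]3CC(=O)c4c(cc(O)c(CC=C(C)C)c4O)O3)cc(O)c2O1 | target

**Step count and risks**

Total step count: 15. Longest linear sequence: 11 steps (steps 1–9, 14, 15).

Steps most likely to fail:

1. Step 4. The hydride transfer from the alkynyl-substituted C–H may be sluggish, or the zwitterion may relax by rotation about C8a–O1 before C–C closure, eroding the chirality transfer. Fallback (sets out from 4, returns at 11): the same C2–C3 bond would be closed by stereoretentive rhodium-carbenoid C–H insertion. Pinnick oxidation of 4 (NaClO2, NaH2PO4, 2-methylbut-2-ene, t-BuOH/H2O) would give 5-bromo-3-[(triisopropylsilyl)oxy]-2-{[(2R)-4-(trimethylsilyl)but-3-yn-2-yl]oxy}benzoic acid F1. 1-Chloro-N,N,2-trimethylprop-1-en-1-amine would convert it under neutral conditions into the acid chloride F2, and diazomethane would give the diazoketone F3. Rh2(OAc)4 in CH2Cl2 should insert the carbenoid into the O1-bound tertiary C–H (six-membered ring, retention at C2) to give the (2S)-chromanone F4. Ionic hydrogenation (Et3SiH, CF3CO2H) would then remove the C4 carbonyl and give 11.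

2. Step 6. The excited acridinium may oxidise the electron-rich bromoarene instead of the carboxylates, the second decarboxylation may stall, or the C3 radical may fragment by loss of the O1 aryloxyl. Fallback (sets out from 9, returns at 11): stepwise removal without photoredox catalysis. Thermal monodecarboxylation of 9 (DMSO, 110 °C, no base) would give monoacid 10, now isolated. Coupling with 2-mercaptopyridine N-oxide (DCC, DMAP, CH2Cl2, dark) would give the O-acyl thiohydroxamate F5, and Barton reductive decarboxylation (t-BuSH, visible light, benzene) would give 11.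

3. Step 14. Protodeboronation may outpace insertion into the electron-rich, peri-substituted chromone, and the diene may bind rhodium or undergo hydroarylation. Fallback (sets out from 16 and 26, returns at 29): the flavanone would be assembled by condensation instead of arylation. Lithiation of 16 (t-BuLi, −78 °C) and a DMF quench would give the (2S)-aldehyde F6. Pyrrolidine-mediated condensation with acetophenone 26 (MeCN, 50 °C) would pass through the 2'-hydroxychalcone F7 and close by oxa-Michael addition of the only free phenol, giving 29 together with its flavanone C2 epimer F8. Because the chroman centre makes these two diastereomers, they would be separated by preparative HPLC, F8 being recycled by amine-mediated equilibration through F7, and 29 rejoins the route.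

**Further compounds**

F1 | step 4 | 5-bromo-3-[(triisopropylsilyl)oxy]-2-{[(2R)-4-(trimethylsilyl)but-3-yn-2-yl]oxy}benzoic acid | C[C@@H](Oc1c(C(=O)O)cc(Br)cc1O[Si](C(C)C)(C(C)C)C(C)C)C#C[Si](C)(C)C
F2 | step 4 | 5-bromo-3-[(triisopropylsilyl)oxy]-2-{[(2R)-4-(trimethylsilyl)but-3-yn-2-yl]oxy}benzoyl chloride | C[C@@H](Oc1c(C(Cl)=O)cc(Br)cc1O[Si](C(C)C)(C(C)C)C(C)C)C#C[Si](C)(C)C
F3 | step 4 | 1-(5-bromo-3-[(triisopropylsilyl)oxy]-2-{[(2R)-4-(trimethylsilyl)but-3-yn-2-yl]oxy}phenyl)-2-diazoethanone | C[C@@H](Oc1c(C(=O)C=[N+]=[N-])cc(Br)cc1O[Si](C(C)C)(C(C)C)C(C)C)C#C[Si](C)(C)C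
F4 | step 4 | (2S)-6-bromo-2-methyl-8-[(triisopropylsilyl)oxy]-2-[(trimethylsilyl)ethynyl]chroman-4-one | C[Si](C)(C)C#C[C@]1(C)CC(=O)c2cc(Br)cc(O[Si](C(C)C)(C(C)C)C(C)C)c2O1
F5 | step 6 | 2-thioxopyridin-1(2H)-yl (2S)-6-bromo-2-methyl-8-[(triisopropylsilyl)oxy]-2-[(trimethylsilyl)ethynyl]chromane-3-carboxylate | C[Si](C)(C)C#C[C@]1(C)C(C(=O)ON3C=CC=CC3=S)Cc2cc(Br)cc(O[Si](C(C)C)(C(C)C)C(C)C)c2O1
F6 | step 14 | (2S)-2-methyl-2-[(1E)-4-methylpenta-1,3-dien-1-yl]-8-[(triisopropylsilyl)oxy]chromane-6-carbaldehyde | CC(C)=C/C=C/[C@]1(C)CCc2cc(C=O)cc(O[Si](C(C)C)(C(C)C)C(C)C)c2O1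
F7 | step 14 | (E)-1-{2,4-bis[(tert-butyldimethylsilyl)oxy]-6-hydroxy-3-(3-methylbut-2-en-1-yl)phenyl}-3-{(2S)-2-methyl-2-[(1E)-4-methylpenta-1,3-dien-1-yl]-8-[(triisopropylsilyl)oxy]chroman-6-yl}prop-2-en-1-one | CC(C)=C/C=C/[C@]1(C)CCc2cc(/C=C/C(=O)c3c(O)cc(O[Si](C)(C)C(C)(C)C)c(CC=C(C)C)c3O[Si](C)(C)C(C)(C)C)cc(O[Si](C(C)C)(C(C)C)C(C)C)c2O1
F8 | step 14 | (2R)-5,7-bis[(tert-butyldimethylsilyl)oxy]-2-{(2S)-2-methyl-2-[(1E)-4-methylpenta-1,3-dien-1-yl]-8-[(triisopropylsilyl)oxy]chroman-6-yl}-6-(3-methylbut-2-en-1-yl)chroman-4-one | CC(C)=C/C=C/[C@]1(C)CCc2cc([C@H]3CC(=O)c4c(cc(O[Si](C)(C)C(C)(C)C)c(CC=C(C)C)c4O[Si](C)(C)C(C)(C)C)O3)cc(O[Si](C(C)C)(C(C)C)C(C)C)c2O1
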